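## Structural features

The target is a flavone: a benzene ring A fused to a 4-pyranone ring C (O1, C2=C3, C4=O), with a phenyl ring B attached through the single C2–C1' bond. Ring A carries a free hydroxyl at C5, hydrogen-bonded to the C4 carbonyl, and a hydrogen sulfate ester at O7; ring B carries a hydrogen sulfate at O3' and free hydroxyls at C4' and C5'. There is no stereocentre, so no stereocentres stand next to each other; every ring atom is sp2. The fragile groups are the aryl O–SO3H monoesters (cleaved by acid and heat, self-catalysed in the free-acid form), the 4',5'-catechol (oxidised easily in base and air) and C2 of the pyranone (open to hard nucleophiles). The difficulty is not a ring but the placement of exactly two sulfates on five phenolic oxygens: O7 must be taken and O5 left, and on ring B one outer oxygen must be taken while the more acidic O4' and the other outer oxygen stay free. Ring B is locally symmetric about the C1'–C4' axis until it is sulfated, so the 3'/5' choice is no issue, but the outer-versus-inner choice is. The key step exploits two facts: C2–C1' is the only carbon–carbon bond between the two oxygenated arenes, and C2 of a chromone is the unsubstituted β-carbon of a vinylogous ester, which takes up an aryl–palladium species regioselectively. Cutting there leaves two halves in each of which the oxygen to be sulfated is the single reactive hydroxyl: O7 beside the chelated O5, and O3' beside an O4'/O5' pair tied into one five-membered ketal.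

## Logic of the disconnections

10 ⇒ 8 (through 9). No skeletal bond is cut. The two sulfate O–H bonds are traced back to O–CH2CCl3 ester bonds, and the O4'–H and O5'–H bonds to the two O–C bonds of one CPh2 ketal. The reason is that 8 is neutral, soluble and chromatographable, and both masks fall to reduction on palladium on carbon at neutral pH, where aryl sulfate monoester anions persist. The gain is that the ionic, acid-labile functionality appears only in the last operation. The demand is that the reduction spares C2=C3 and the S–OAr bonds and that the final protonation of 9 is cold and brief.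

8 ⇒ 7 + 5 (key disconnection). The C2–C1' bond is cut. In one sentence: 8 is made by oxidative arylation of the unfunctionalised C2–H of 7 with 5. The cut separates the two oxygenation domains, so each sulfate is installed on a small fragment where only one hydroxyl can react, and ring C is never built because it is already present in 6. The gain is the step from a 2-arylchromone with five differentiated oxygens to one bicyclic and one monocyclic piece. The demand is arylation at C2 and not C3, a net oxidation that restores C2=C3, and tolerance of the chelated 5-OH, the sulfate diesters and the ketal.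

7 ⇒ 6. The O7–S bond is cut. In 6 the 7-OH is the only acidic, non-chelated hydroxyl, so the forward step must only stop at mono-sulfonylation.

5 ⇒ 4. The O–S bond on the ring B fragment is cut. 4 has a single hydroxyl, so no selectivity is demanded; the boronate must merely survive an amine base and a sulfonylating agent.

4 ⇒ 3. The C–B bond is cut back to a C–Br bond. The bromide fixes the later C1' position, meta to the free hydroxyl, which no electrophilic substitution of the ring would reach. The demand is a borylation that tolerates a free phenol.

3 ⇒ 2. The two O–CPh2 bonds are cut. 2 is symmetric, so either adjacent pair of hydroxyls gives the same ketal and exactly one outer hydroxyl is left. This is where O3' is distinguished from O4' and O5' in one step.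

2 ⇒ 1. The three O–CH3 bonds are cut, leading to a catalogue arene that already has the bromine para to the central oxygen.

## Other disconnections considered

Alternative 1: the route most chemists would draw first. Cut O1–C2 and the C3–C(carbonyl) bond of ring C. The forward key step is a Baker–Venkataraman acyl transfer to the 1,3-diketone A1, followed by acid cyclodehydration. Ring C is then formed under strong base and closed under acid; the base excludes sulfate diesters and the acid endangers the ketal and the acetal groups of A1. Sulfation would therefore have to follow ring formation, which requires a third class of protecting group on O7 and O3' and its separate removal. The sequence is linear and roughly half as long again as the chosen one, and it rebuilds a ring that 6 supplies ready-made.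

Alternative 2: an aryne annulation. Cut O1–C8a and C4–C4a. In the forward step, fluoride (CsF) releases the 3,5-dioxygenated aryne A3 from silyl triflate A2. The carboxylate of arylpropiolic acid A4 should add through oxygen to the aryne carbon remote from the flanking alkoxy group, leaving the aryl anion next to the inductively withdrawing C–O bond. Acyl transfer to that carbon gives the 2-hydroxyaryl ynone A5, and 6-endo oxa-Michael closure gives the flavone with the correct 5,7-pattern. This plan also passes both tests, and the regiochemistry is defensible. It is longer, however: A2 needs several steps (halogenation, silylation, retro-Brook shift, triflation) and A4 needs three more from 3. The closure of A5 can also go 5-exo to an aurone. Fluoride and carboxylate rule out carrying sulfate diesters, so O5 and O7 emerge identically protected and sulfation again comes late.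

Alternative 3: late C5'–O bond formation. Cut the C5'–O bond. The forward step is ortho-oxygenation of the 4'-phenol of the 3',4'-dioxygenated flavone A6 with the pentavalent iodine reagent IBX to the ortho-quinone A7, followed by reduction. The phenol to be oxidised is para to the electron-poor chromone and ortho to a sulfate ester, which is the class least suited to an oxygen transfer that depends on an electron-rich ring. Reaching A6 also requires sulfating O3' in the presence of the more acidic O4' on a catechol, where the ketal device of 3 cannot distinguish the two oxygens. The differentiation problem becomes harder, not easier.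

Key step: step 6

Assumption 1: the target is drawn as the neutral bis(hydrogen sulfate), so the route ends with protonation of the diammonium salt 9; the free acid must be kept cold and lyophilised at once, because aryl hydrogen sulfates hydrolyse under their own acidity.
Assumption 2: 5-bromo-1,2,3-trimethoxybenzene (1), 5,7-dihydroxychromone (6) and 2,2,2-trichloroethyl chlorosulfate are taken as catalogue materials.

## Route

Step 1
Reactants: 1 5-bromo-1,2,3-trimethoxybenzene
Product: 2 5-bromobenzene-1,2,3-triol
Conditions: BBr3 (4 equiv), CH2Cl2, −78 °C to rt; then H2O, 0 °C; used without storage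
Reagents that add atoms: none
Why: Lewis-acid ether cleavage (BBr3 demethylation): bromide attacks the methyl group of each boron-complexed ether and aqueous work-up frees the triol; the aryl bromide is inert.

Step 2
Reactants: 2 5-bromobenzene-1,2,3-triol
Product: 3 6-bromo-2,2-diphenyl-1,3-benzodioxol-4-ol
Conditions: Ph2CCl2 (1.2 equiv), neat, 170 °C, 20 min, HCl vented
Reagents that add atoms: dichlorodiphenylmethane, ClC(Cl)(c1ccccc1)c1ccccc1
Why: Diphenylmethylene ketal formation by two successive substitutions at the benzhydrylic dichloride through the stabilised chlorodiphenylmethyl cation. Only two adjacent hydroxyls can close the five-membered ring, and the symmetry of 2 makes both possible pairs identical, so one outer hydroxyl is left free without any regiochemical choice.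

Step 3
Reactants: 3 6-bromo-2,2-diphenyl-1,3-benzodioxol-4-ol
Product: 4 2,2-diphenyl-6-(4,4,5,5-tetramethyl-1,3,2-dioxaborolan-2-yl)-1,3-benzodioxol-4-ol
Conditions: B2pin2 (1.5 equiv), PdCl2(dppf) (5 mol %), KOAc (4 equiv), 1,4-dioxane, 90 °C
Reagents that add atoms: bis(pinacolato)diboron, CC1(C)OB(OC1(C)C)B1OC(C)(C)C(C)(C)O1
Why: Miyaura borylation: oxidative addition of the C–Br bond to zerovalent palladium, acetate-assisted transmetalation with the diboron and reductive elimination. Free phenols are tolerated with the weak base KOAc, and the diaryl ketal is inert.

Step 4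
Reactants: 4 2,2-diphenyl-6-(4,4,5,5-tetramethyl-1,3,2-dioxaborolan-2-yl)-1,3-benzodioxol-4-ol
Product: 5 2,2-diphenyl-6-(4,4,5,5-tetramethyl-1,3,2-dioxaborolan-2-yl)-1,3-benzodioxol-4-yl 2,2,2-trichloroethyl sulfate
Conditions: Cl3CCH2OSO2Cl (1.2 equiv), Et3N (1.5 equiv), DMAP (0.2 equiv), THF, 0 °C to rt
Reagents that add atoms: 2,2,2-trichloroethyl chlorosulfate, O=S(=O)(Cl)OCC(Cl)(Cl)Cl
Why: O-sulfonylation of the only hydroxyl with a chlorosulfate gives the trichloroethyl-protected aryl sulfate diester; the pinacol boronate does not react with amine base or chlorosulfate.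

Step 5
Reactants: 6 5,7-dihydroxy-4H-chromen-4-one
Product: 7 5-hydroxy-4-oxo-4H-chromen-7-yl 2,2,2-trichloroethyl sulfate
Conditions: Cl3CCH2OSO2Cl (1.05 equiv), Et3N (1.1 equiv), DMAP (0.1 equiv), THF, −20 to 0 °C
Reagents that add atoms: 2,2,2-trichloroethyl chlorosulfate, O=S(=O)(Cl)OCC(Cl)(Cl)Cl
Why: Chemoselective O-sulfonylation: the 7-OH is a vinylogous carboxylic acid (para to the C4 carbonyl) and is the only hydroxyl ionised by one equivalent of amine, whereas the 5-OH is held in a six-membered hydrogen bond to C4=O and is a poor nucleophile.

Step 6
Reactants: 7 5-hydroxy-4-oxo-4H-chromen-7-yl 2,2,2-trichloroethyl sulfate; 5 2,2-diphenyl-6-(4,4,5,5-tetramethyl-1,3,2-dioxaborolan-2-yl)-1,3-benzodioxol-4-yl 2,2,2-trichloroethyl sulfate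
Product: 8 5-hydroxy-2-[2,2-diphenyl-7-(2,2,2-trichloroethoxysulfonyloxy)-1,3-benzodioxol-5-yl]-4-oxo-4H-chromen-7-yl 2,2,2-trichloroethyl sulfate (4',5'-O-diphenylmethylene-tricetin 7,3'-bis(trichloroethyl sulfate))
Conditions: 5 (1.5 equiv), Pd(OCOCF3)2 (10 mol %), 5-nitro-1,10-phenanthroline (20 mol %), O2 (1 atm), DMSO, 100 °C
Reagents that add atoms: none
Why: Oxidative boron-Heck reaction, that is, C2-arylation of a chromone by an arylboron reagent under divalent palladium catalysis, a known reaction type for chromones and arylboronic pinacol esters. Transmetalation of 5 to the phenanthroline-bound divalent palladium trifluoroacetate gives an aryl–palladium species that coordinates the C2=C3 bond of 7. Migratory insertion delivers the aryl group to C2, the electrophilic β-carbon of the vinylogous ester, and places palladium at C3 as an enolate; the opposite regiochemistry would put palladium on the oxygen-bearing carbon without enolate stabilisation, and C3 products could arise only from electrophilic C–H palladation of the chromone, which fast transmetalation of the boronate should outrun. Because the C2–H is anti to palladium after syn insertion, the C-bound enolate must pass through its O-bound form to reach the face syn to that hydrogen before β-hydride elimination releases 8; the base-free, oxidising medium disfavours the competing protonation of the enolate. Zerovalent palladium is reoxidised by O2. No ring is closed and no stereocentre is formed: the step only joins ring B to ring C and restores C2=C3. The electron-withdrawing sulfate diester at O7 and the hydrogen bond from the 5-OH to C4=O both raise the electrophilicity of C2, and the sulfate diester meta to boron in 5 slows protodeboronation and oxidative homocoupling. The trichloroethyl sulfate diesters and the diaryl ketal offer nothing that divalent palladium, O2 or DMSO should attack in the absence of base.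

Step 7
Reactants: 8 4',5'-O-diphenylmethylene-tricetin 7,3'-bis(trichloroethyl sulfate)
Product: 10 tricetin 7,3'-disulfate (5-hydroxy-2-[3,4-dihydroxy-5-(sulfooxy)phenyl]-4-oxo-4H-chromen-7-yl hydrogen sulfate), via diammonium disulfate salt 9 (not isolated)
Conditions: Pd/C (10 wt %), HCO2NH4 (10 equiv), MeOH/THF 2:1, rt; then H2 (1 atm), rt; filter, evaporate cold; then 1 M aq HCl (2.0 equiv), 0 °C; C18 reverse phase (H2O/MeCN, 0.1 % HCO2H), lyophilise
Reagents that add atoms: none
Why: Reductive fragmentation of the trichloroethyl groups (two-electron reduction of a C–Cl bond, then β-elimination of the sulfate monoester anion with release of 1,1-dichloroethene), followed by hydrogenolysis of the two doubly benzylic C–O bonds of the ketal to diphenylmethane. Aryl sulfate monoester anions are stable to neutral hydrogenation and the vinylogous ester C2=C3 is slow to reduce at rt and 1 atm; hydrogen gas is admitted only after the formate stage so that no partly dechlorinated ester can form. Stoichiometric acid then converts salt 9 into the drawn acid form.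

## Compound list

1 | 5-bromo-1,2,3-trimethoxybenzene | COc1cc(Br)cc(OC)c1OC | starting material
2 | 5-bromobenzene-1,2,3-triol | Oc1cc(Br)cc(O)c1O | intermediate
3 | 6-bromo-2,2-diphenyl-1,3-benzodioxol-4-ol | Oc1cc(Br)cc2OC(c3ccccc3)(c3ccccc3)Oc12 | intermediate
4 | 2,2-diphenyl-6-(4,4,5,5-tetramethyl-1,3,2-dioxaborolan-2-yl)-1,3-benzodioxol-4-ol | Oc1cc(B2OC(C)(C)C(C)(C)O2)cc2OC(c3ccccc3)(c3ccccc3)Oc12 | intermediate
5 | 2,2-diphenyl-6-(4,4,5,5-tetramethyl-1,3,2-dioxaborolan-2-yl)-1,3-benzodioxol-4-yl 2,2,2-trichloroethyl sulfate | ClC(Cl)(Cl)COS(=O)(=O)Oc1cc(B2OC(C)(C)C(C)(C)O2)cc2OC(c3ccccc3)(c3ccccc3)Oc12 | intermediate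
6 | 5,7-dihydroxy-4H-chromen-4-one | O=c1ccoc2cc(O)cc(O)c12 | starting material
7 | 5-hydroxy-4-oxo-4H-chromen-7-yl 2,2,2-trichloroethyl sulfate | O=c1ccoc2cc(OS(=O)(=O)OCC(Cl)(Cl)Cl)cc(O)c12 | intermediate
8 | 5-hydroxy-2-[2,2-diphenyl-7-(2,2,2-trichloroethoxysulfonyloxy)-1,3-benzodioxol-5-yl]-4-oxo-4H-chromen-7-yl 2,2,2-trichloroethyl sulfate | O=c1cc(-c2cc(OS(=O)(=O)OCC(Cl)(Cl)Cl)c3OC(c4ccccc4)(c4ccccc4)Oc3c2)oc2cc(OS(=O)(=O)OCC(Cl)(Cl)Cl)cc(O)c12 | intermediate
9 | diammonium 5-hydroxy-2-(3,4-dihydroxy-5-sulfonatooxyphenyl)-4-oxo-4H-chromen-7-yl sulfate | [NH4+].[NH4+].O=c1cc(-c2cc(O)c(O)c(OS(=O)(=O)[O-])c2)oc2cc(OS(=O)(=O)[O-])cc(O)c12 | intermediate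
10 | tricetin 7,3'-disulfate | O=c1cc(-c2cc(O)c(O)c(OS(=O)(=O)O)c2)oc2cc(OS(=O)(=O)O)cc(O)c12 | target

## Step count and least certain steps

Total steps: 7. Longest linear sequence: 6 (steps 1, 2, 3, 4, 6, 7); step 5 is the one-step side branch.

Step 6 (key step). The most likely failures are:
- protonation of the C3 palladium enolate before β-hydride elimination, so that the reaction stops at simple conjugate addition;
- sequestration of palladium by the 5-hydroxy-4-keto chelate;
- oxidative homocoupling or oxidation of the boronate by the peroxide formed from O2;
- slow attack of transient zerovalent palladium on the C–Cl bonds.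

Fallback: separate the C–C bond formation from the oxidation. Setting out from 7 and 5, a redox-neutral Hayashi–Miyaura 1,4-addition with monovalent rhodium ([Rh(OH)(cod)]2, 1,4-dioxane/H2O, 60 °C) should give the racemic 2,3-dihydro compound, flavanone F1. A separate dehydrogenation with DDQ in 1,4-dioxane at 95 °C, a standard conversion of 5-hydroxyflavanones, then comes back to the route at 8.

Step 7. The risks are:
- loss of single chlorine atoms from the trichloroethyl groups without fragmentation if hydrogen is admitted too early;
- ammonolysis of the activated O7 sulfate diester before it is unmasked;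
- over-reduction of C2=C3 during the slower ketal hydrogenolysis;
- hydrolysis of the sulfates during acidification.

Fallback: remove the ketal first and avoid hydrogen gas. Setting out from 8, acidolysis in AcOH/H2O 4:1 at 90 °C (sulfate diesters are acid-stable) should give the catechol bis(trichloroethyl sulfate) F2. Zinc dust with HCO2NH4 in MeOH at rt then unmasks both sulfates and comes back to the route at 9, which is acidified as in step 7.

Step 3. The risk is binding of the phenoxide to palladium, with protodebromination, or Suzuki coupling of the phenoxide-activated product with unreacted bromide.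

Fallback: mask the phenol before the palladium step. Setting out from 3, sulfonylation with Cl3CCH2OSO2Cl and Et3N should give the bromoaryl trichloroethyl sulfate F3. Its Miyaura borylation (B2pin2, PdCl2(dppf), KOAc, 1,4-dioxane, 80 °C) comes back to the route at 5, so step 4 is no longer needed.

Step 5. The risk is a second sulfonylation at O5 once O7 is consumed, or DMAP-mediated sulfuryl transfer between phenols, giving mixtures.

Fallback: lock O5 before sulfonylation. Setting out from 6, BF3·OEt2 in CH2Cl2 should give the difluoroboron chelate F4, in which boron bridges O5 and the C4 carbonyl oxygen. Sulfonylation of the one remaining hydroxyl gives the chelated sulfate diester F5, and warming in MeOH releases the chelate and comes back to the route at 7.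

## Further compounds

F1 | step 6 | rac-5-hydroxy-2-[2,2-diphenyl-7-(2,2,2-trichloroethoxysulfonyloxy)-1,3-benzodioxol-5-yl]-4-oxo-3,4-dihydro-2H-chromen-7-yl 2,2,2-trichloroethyl sulfate (racemic flavanone) | O=C1CC(c2cc(OS(=O)(=O)OCC(Cl)(Cl)Cl)c3OC(c4ccccc4)(c4ccccc4)Oc3c2)Oc2cc(OS(=O)(=O)OCC(Cl)(Cl)Cl)cc(O)c12
F2 | step 7 | 2-[3,4-dihydroxy-5-(2,2,2-trichloroethoxysulfonyloxy)phenyl]-5-hydroxy-4-oxo-4H-chromen-7-yl 2,2,2-trichloroethyl sulfate | O=c1cc(-c2cc(O)c(O)c(OS(=O)(=O)OCC(Cl)(Cl)Cl)c2)oc2cc(OS(=O)(=O)OCC(Cl)(Cl)Cl)cc(O)c12
F3 | step 3 | 6-bromo-2,2-diphenyl-1,3-benzodioxol-4-yl 2,2,2-trichloroethyl sulfate | ClC(Cl)(Cl)COS(=O)(=O)Oc1cc(Br)cc2OC(c3ccccc3)(c3ccccc3)Oc12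
F4 | step 5 | difluoroboron chelate of 5,7-dihydroxychromone (boron bound to O5 and to the C4 carbonyl oxygen, 7-OH free) | F[B-]1(F)Oc2cc(O)cc3OC=CC(=[O+]1)c23
F5 | step 5 | difluoroboron chelate of 5-hydroxy-4-oxo-4H-chromen-7-yl 2,2,2-trichloroethyl sulfate | F[B-]1(F)Oc2cc(OS(=O)(=O)OCC(Cl)(Cl)Cl)cc3OC=CC(=[O+]1)c23
A1 | alternative 1 | 1-[2-hydroxy-4,6-bis(methoxymethoxy)phenyl]-3-[7-(methoxymethoxy)-2,2-diphenyl-1,3-benzodioxol-5-yl]propane-1,3-dione | COCOc1cc(O)c(C(=O)CC(=O)c2cc(OCOC)c3OC(c4ccccc4)(c4ccccc4)Oc3c2)c(OCOC)c1
A2 | alternative 2 | 3,5-bis(methoxymethoxy)-2-(trimethylsilyl)phenyl trifluoromethanesulfonate | C[Si](C)(C)c1c(OCOC)cc(OCOC)cc1OS(=O)(=O)C(F)(F)F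
A3 | alternative 2 | 3,5-bis(methoxymethoxy)benzyne | C1#CC(OCOC)=CC(OCOC)=C1
A4 | alternative 2 | 3-[7-(methoxymethoxy)-2,2-diphenyl-1,3-benzodioxol-5-yl]prop-2-ynoic acid | OC(=O)C#Cc1cc(OCOC)c2OC(c3ccccc3)(c3ccccc3)Oc2c1
A5 | alternative 2 | 1-[2-hydroxy-4,6-bis(methoxymethoxy)phenyl]-3-[7-(methoxymethoxy)-2,2-diphenyl-1,3-benzodioxol-5-yl]prop-2-yn-1-one | COCOc1cc(O)c(C(=O)C#Cc2cc(OCOC)c3OC(c4ccccc4)(c4ccccc4)Oc3c2)c(OCOC)c1
A6 | alternative 3 | 5-hydroxy-2-[4-hydroxy-3-(2,2,2-trichloroethoxysulfonyloxy)phenyl]-4-oxo-4H-chromen-7-yl 2,2,2-trichloroethyl sulfate | O=c1cc(-c2ccc(O)c(OS(=O)(=O)OCC(Cl)(Cl)Cl)c2)oc2cc(OS(=O)(=O)OCC(Cl)(Cl)Cl)cc(O)c12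
A7 | alternative 3 | 2-[3,4-dioxo-5-(2,2,2-trichloroethoxysulfonyloxy)cyclohexa-1,5-dien-1-yl]-5-hydroxy-4-oxo-4H-chromen-7-yl 2,2,2-trichloroethyl sulfate (ortho-quinone) | O=c1cc(C2=CC(=O)C(=O)C(OS(=O)(=O)OCC(Cl)(Cl)Cl)=C2)oc2cc(OS(=O)(=O)OCC(Cl)(Cl)Cl)cc(O)c12
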